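Ring C is disconnected at the two bonds that join it to ring A, O1–C8a and C4–C4a. Ring A is delivered as 3,5-dimethoxybenzyne and the rest of the molecule, ring B included, as a 2-arylacrylic acid. In one operation the carboxylate adds to the aryne, the aryl anion takes over the acyl group (net insertion into the acid C–O bond) and the phenoxide closes ring C by oxa-Michael addition. The step exploits the ortho placement of O1 and the C4 carbonyl on ring A and the C5 oxygen beside C4a, which polarises the aryne so that oxygen goes to C8a and the acyl group to C4a. C3 is then hydroxylated enantioselectively and the phenols are released.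

Key step: step 8

Assumption: the (−)-antipode of the [(8,8-dimethoxycamphoryl)sulfonyl]oxaziridine is taken to attack the enolate face that gives (S) at C3, by analogy with 3-benzyl-5,7-dimethoxychroman-4-one enolates (same priority order OH > C4 > C2 > C3 substituent); if the C3 aryl group reverses the sense, the (+)-antipode is used in the same step.

Step 1
Reactants: 1 3,5-dimethoxyphenol
Product: 2 3,5-dimethoxyphenyl N-isopropylcarbamate
Conditions: i-PrNCO, Et3N (cat.), CH2Cl2, rt
Reagents that add atoms: isopropyl isocyanate CC(C)N=C=O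
Why: Base-catalysed addition of the phenol to the isocyanate gives the carbamate, which serves as the directing group for ortho-metalation and is later removable under mild base.

Step 2
Reactants: 2 3,5-dimethoxyphenyl N-isopropylcarbamate
Product: 5 3,5-dimethoxy-2-(trimethylsilyl)phenyl N-isopropylcarbamate, via N-silyl carbamate 3 (not isolated), via C-silylated N-silyl carbamate 4 (not isolated)
Conditions: t-BuMe2SiOTf, TMEDA, Et2O, 0 °C to rt; then n-BuLi, TMEDA, −78 °C; Me3SiCl, −78 °C to rt; aq NaHSO4
Reagents that add atoms: chlorotrimethylsilane C[Si](C)(C)Cl; tert-butyldimethylsilyl triflate CC(C)(C)[Si](C)(C)OS(=O)(=O)C(F)(F)F (its silyl group stays only in 3 and 4)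
Why: Directed ortho-metalation: the N-silylated carbamate steers n-BuLi to the ring carbon between the carbamate and a methoxy group, Me3SiCl traps the aryllithium, and the N-silyl group is lost on acidic work-up.

Step 3
Reactants: 5 3,5-dimethoxy-2-(trimethylsilyl)phenyl N-isopropylcarbamate
Product: 7 3,5-dimethoxy-2-(trimethylsilyl)phenyl trifluoromethanesulfonate, via 3,5-dimethoxy-2-(trimethylsilyl)phenol 6 (not isolated)
Conditions: DBU, Et2NH, MeCN, 40 °C; then PhNTf2, rt
Reagents that add atoms: N-phenylbis(trifluoromethanesulfonimide) O=S(=O)(N(c1ccccc1)S(=O)(=O)C(F)(F)F)C(F)(F)F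
Why: E1cB cleavage of the secondary carbamate (the isocyanate is trapped by Et2NH) frees the phenoxide, which is triflated in the same flask to give the ortho-silylaryl triflate aryne precursor.

Step 4
Reactants: 8 1-(2,4-dihydroxyphenyl)ethan-1-one
Product: 9 1-[2,4-dihydroxy-3-(3-methylbut-2-en-1-yl)phenyl]ethan-1-one
Conditions: prenyl bromide, 10% aq KOH, 0 °C to rt; chromatography
Reagents that add atoms: prenyl bromide CC(C)=CCBr
Why: Nuclear C-alkylation of the resorcinolate in water occurs at C3, the carbon flanked by both oxygens, and the 5-prenyl and O-prenyl side products are separated.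

Step 5
Reactants: 9 1-[2,4-dihydroxy-3-(3-methylbut-2-en-1-yl)phenyl]ethan-1-one
Product: 11 1-[4-(allyloxy)-2-methoxy-3-(3-methylbut-2-en-1-yl)phenyl]ethan-1-one, via 4-O-allyl phenol 10 (not isolated)
Conditions: allyl bromide (1.05 equiv), K2CO3, DMF, rt; then MeI (3 equiv), 50 °C
Reagents that add atoms: allyl bromide C=CCBr; iodomethane CI
Why: Two Williamson etherifications in sequence: the free 4-OH reacts first at room temperature, and the hydrogen-bonded 2-OH is methylated only on heating with excess MeI.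

Step 6
Reactants: 11 1-[4-(allyloxy)-2-methoxy-3-(3-methylbut-2-en-1-yl)phenyl]ethan-1-one
Product: 13 1-[4-(allyloxy)-2-methoxy-3-(3-methylbut-2-en-1-yl)phenyl]ethenyl trifluoromethanesulfonate, via potassium enolate 12 (not isolated)
Conditions: KN(SiMe3)2, THF, −78 °C; then PhNTf2, −78 to 0 °C; aq NH4Cl
Reagents that add atoms: N-phenylbis(trifluoromethanesulfonimide) O=S(=O)(N(c1ccccc1)S(=O)(=O)C(F)(F)F)C(F)(F)F
Why: The methyl ketone has a single enolisation site, so O-triflation of its potassium enolate gives the terminal enol triflate.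

Step 7
Reactants: 13 1-[4-(allyloxy)-2-methoxy-3-(3-methylbut-2-en-1-yl)phenyl]ethenyl trifluoromethanesulfonate
Product: 14 2-[4-(allyloxy)-2-methoxy-3-(3-methylbut-2-en-1-yl)phenyl]prop-2-enoic acid
Conditions: Pd(OAc)2 (5 mol %), PPh3 (10 mol %), CO (1 atm), KOAc, DMF, rt to 50 °C; aqueous citric acid work-up
Reagents that add atoms: carbon monoxide [C-]#[O+]; potassium acetate CC(=O)[O-].[K+] (oxygen of the carboxyl OH, through the mixed anhydride); water O (hydrolysis of the mixed anhydride)
Why: Palladium-catalysed hydroxycarbonylation: the enol triflate adds oxidatively to zerovalent palladium at room temperature (much faster than ionisation of the aryl allyl ether), CO inserts, and acetate then water release the acrylic acid.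

Step 8
Reactants: 14 2-[4-(allyloxy)-2-methoxy-3-(3-methylbut-2-en-1-yl)phenyl]prop-2-enoic acid; 7 3,5-dimethoxy-2-(trimethylsilyl)phenyl trifluoromethanesulfonate
Product: 17 racemic 3-[4-(allyloxy)-2-methoxy-3-(3-methylbut-2-en-1-yl)phenyl]-5,7-dimethoxychroman-4-one, via 3,5-dimethoxybenzyne 15 (not isolated), via 2-hydroxyaryl enone 16 (not isolated)
Conditions: 7 (1.2 equiv), CsF (4 equiv), THF, 125 °C, sealed tube
Reagents that add atoms: none
Why: CsF removes the silyl group of 7 and triflate leaves to give aryne 15; the cesium carboxylate of 14 adds through oxygen to the aryne carbon remote from the flanking methoxy group, and the aryl anion formed beside that methoxy group attacks the ester carbonyl and opens the four-membered adduct to the 2-acylphenoxide of 16 (net aryne insertion into the acid C–O bond, making C8a–O1 and C4a–C4). The phenoxide then closes ring C by 6-endo-trig oxa-Michael addition to the α-aryl enone (O1–C2) and the enolate is protonated. The closest known reaction type is the aryne annulation of acrylic acids to chroman-4-ones under these conditions. The only new stereocenter, C3, arises by unselective protonation and is racemic on purpose, because step 9 passes through the planar enolate again. The selectivity needed is the regiochemistry of aryne capture, secured by the methoxy group that becomes C5–OMe, whose inductive and distortion effects send the nucleophile to the distal carbon. The aryne precursor is kept near one equivalent so that the enolisable product is not arylated.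

Step 9
Reactants: 17 racemic 3-[4-(allyloxy)-2-methoxy-3-(3-methylbut-2-en-1-yl)phenyl]-5,7-dimethoxychroman-4-one
Product: 19 (3S)-3-[4-(allyloxy)-2-methoxy-3-(3-methylbut-2-en-1-yl)phenyl]-3-hydroxy-5,7-dimethoxychroman-4-one, via sodium enolate 18 (not isolated)
Conditions: NaN(SiMe3)2, THF, −78 °C; then (−)-[(8,8-dimethoxycamphoryl)sulfonyl]oxaziridine, −78 to −40 °C; aq NH4Cl
Reagents that add atoms: (−)-[(8,8-dimethoxycamphoryl)sulfonyl]oxaziridine, the antipode derived from (1R)-(−)-10-camphorsulfonic acid, CC1(C)[C@H]2CC[C@@]13CS(=O)(=O)N4O[C@]34C2(OC)OC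
Why: Davis oxidation: enolate 18 is planar at C3 and the camphor-derived N-sulfonyloxaziridine, the variant matched to chromanone enolates with a peri C5 alkoxy group, transfers oxygen to one face under reagent control, setting C3 as S under the stated assumption without touching the prenyl or allyl alkenes.

Step 10
Reactants: 19 (3S)-3-[4-(allyloxy)-2-methoxy-3-(3-methylbut-2-en-1-yl)phenyl]-3-hydroxy-5,7-dimethoxychroman-4-one
Product: 20 (3S)-3-[4-(allyloxy)-2-methoxy-3-(3-methylbut-2-en-1-yl)phenyl]-3,5-dihydroxy-7-methoxychroman-4-one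
Conditions: MgI2·OEt2 (4 equiv), THF, 60 °C; aq NH4Cl
Reagents that add atoms: none
Why: Chelation-assisted demethylation: magnesium bridges the C4 carbonyl and the peri C5 methoxy oxygen and iodide removes that methyl group by SN2, while the unchelated C7 and C2' methyl ethers, the allyl ether and the prenyl group are expected to remain, as with other prenylated 5-methoxychromanones.

Step 11
Reactants: 20 (3S)-3-[4-(allyloxy)-2-methoxy-3-(3-methylbut-2-en-1-yl)phenyl]-3,5-dihydroxy-7-methoxychroman-4-one
Product: 21 (3S)-3,5-dihydroxy-3-[4-hydroxy-2-methoxy-3-(3-methylbut-2-en-1-yl)phenyl]-7-methoxychroman-4-one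
Conditions: Pd(PPh3)4 (5 mol %), morpholine, THF, rt
Reagents that add atoms: none
Why: Tsuji–Trost deallylation: zerovalent palladium ionises the aryl allyl ether to a π-allyl complex that morpholine captures, under neutral conditions that leave the C-prenyl group and the quaternary C3 carbinol untouched.

Compound list
1 | 3,5-dimethoxyphenol | COc1cc(O)cc(OC)c1 | starting material
2 | 3,5-dimethoxyphenyl N-isopropylcarbamate | COc1cc(OC)cc(OC(=O)NC(C)C)c1 | intermediate
3 | 3,5-dimethoxyphenyl N-(tert-butyldimethylsilyl)-N-isopropylcarbamate (not isolated) | COc1cc(OC)cc(OC(=O)N(C(C)C)[Si](C)(C)C(C)(C)C)c1 | intermediate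
4 | 3,5-dimethoxy-2-(trimethylsilyl)phenyl N-(tert-butyldimethylsilyl)-N-isopropylcarbamate (not isolated) | COc1cc(OC)c([Si](C)(C)C)c(OC(=O)N(C(C)C)[Si](C)(C)C(C)(C)C)c1 | intermediate
5 | 3,5-dimethoxy-2-(trimethylsilyl)phenyl N-isopropylcarbamate | COc1cc(OC)c([Si](C)(C)C)c(OC(=O)NC(C)C)c1 | intermediate
6 | 3,5-dimethoxy-2-(trimethylsilyl)phenol (not isolated, present as its DBU salt) | COc1cc(OC)c([Si](C)(C)C)c(O)c1 | intermediate
7 | 3,5-dimethoxy-2-(trimethylsilyl)phenyl trifluoromethanesulfonate | COc1cc(OC)c([Si](C)(C)C)c(OS(=O)(=O)C(F)(F)F)c1 | intermediate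
8 | 1-(2,4-dihydroxyphenyl)ethan-1-one | CC(=O)c1ccc(O)cc1O | starting material
9 | 1-[2,4-dihydroxy-3-(3-methylbut-2-en-1-yl)phenyl]ethan-1-one | CC(=O)c1ccc(O)c(CC=C(C)C)c1O | intermediate
10 | 1-[4-(allyloxy)-2-hydroxy-3-(3-methylbut-2-en-1-yl)phenyl]ethan-1-one (not isolated) | CC(=O)c1ccc(OCC=C)c(CC=C(C)C)c1O | intermediate
11 | 1-[4-(allyloxy)-2-methoxy-3-(3-methylbut-2-en-1-yl)phenyl]ethan-1-one | CC(=O)c1ccc(OCC=C)c(CC=C(C)C)c1OC | intermediate
12 | potassium enolate of 11 (not isolated) | C=C([O-])c1ccc(OCC=C)c(CC=C(C)C)c1OC.[K+] | intermediate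
13 | 1-[4-(allyloxy)-2-methoxy-3-(3-methylbut-2-en-1-yl)phenyl]ethenyl trifluoromethanesulfonate | C=C(OS(=O)(=O)C(F)(F)F)c1ccc(OCC=C)c(CC=C(C)C)c1OC | intermediate
14 | 2-[4-(allyloxy)-2-methoxy-3-(3-methylbut-2-en-1-yl)phenyl]prop-2-enoic acid | C=C(C(=O)O)c1ccc(OCC=C)c(CC=C(C)C)c1OC | intermediate
15 | 3,5-dimethoxybenzyne (1,2-didehydro-3,5-dimethoxybenzene, not isolated) | COC1=CC(OC)=CC#C1 | intermediate
16 | 2-[4-(allyloxy)-2-methoxy-3-(3-methylbut-2-en-1-yl)phenyl]-1-(2-hydroxy-4,6-dimethoxyphenyl)prop-2-en-1-one (not isolated, present as its cesium phenoxide) | C=C(C(=O)c1c(O)cc(OC)cc1OC)c1ccc(OCC=C)c(CC=C(C)C)c1OC | intermediate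
17 | racemic 3-[4-(allyloxy)-2-methoxy-3-(3-methylbut-2-en-1-yl)phenyl]-5,7-dimethoxychroman-4-one | COc1cc(OC)c2c(c1)OCC(c1ccc(OCC=C)c(CC=C(C)C)c1OC)C2=O | intermediate
18 | sodium enolate of 17 (not isolated) | COc1cc(OC)c2c(c1)OCC(c1ccc(OCC=C)c(CC=C(C)C)c1OC)=C2[O-].[Na+] | intermediate
19 | (3S)-3-[4-(allyloxy)-2-methoxy-3-(3-methylbut-2-en-1-yl)phenyl]-3-hydroxy-5,7-dimethoxychroman-4-one | COc1cc(OC)c2c(c1)OC[C@@](O)(c1ccc(OCC=C)c(CC=C(C)C)c1OC)C2=O | intermediate
20 | (3S)-3-[4-(allyloxy)-2-methoxy-3-(3-methylbut-2-en-1-yl)phenyl]-3,5-dihydroxy-7-methoxychroman-4-one | COc1cc(O)c2c(c1)OC[C@@](O)(c1ccc(OCC=C)c(CC=C(C)C)c1OC)C2=O | intermediate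
21 | (3S)-3,5-dihydroxy-3-[4-hydroxy-2-methoxy-3-(3-methylbut-2-en-1-yl)phenyl]-7-methoxychroman-4-one | COc1cc(O)c2c(c1)OC[C@@](O)(c1ccc(O)c(CC=C(C)C)c1OC)C2=O | target

Total step count: 11. Longest linear sequence: 8 steps (steps 4 to 11, from 8); the aryne precursor 7 is made in 3 steps (steps 1 to 3).

Steps most likely to fail

Step 8. The aryl anion may be protonated before acyl transfer, leaving the aryl ester. Surplus aryne may arylate the enolisable product, or the acrylic acid may oligomerise at 125 °C. The fallback sets out from 1 and 14 and rejoins the route at 17; it replaces the one-pot annulation by stepwise acylation of a ring A organolithium followed by oxa-Michael closure. Compound 1 is protected with MOMCl and i-Pr2NEt as 1,3-dimethoxy-5-(methoxymethoxy)benzene F1. Acid 14 is condensed with MeNHOMe·HCl (N-ethyl-N'-(3-dimethylaminopropyl)carbodiimide hydrochloride, i-Pr2NEt) to N-methoxy-N-methyl-2-[4-(allyloxy)-2-methoxy-3-(3-methylbut-2-en-1-yl)phenyl]prop-2-enamide F2. F1 is lithiated with n-BuLi in THF at 0 °C between the OMOM and OMe groups and added to F2 at −78 °C to give 2-[4-(allyloxy)-2-methoxy-3-(3-methylbut-2-en-1-yl)phenyl]-1-[2,4-dimethoxy-6-(methoxymethoxy)phenyl]prop-2-en-1-one F3. Catalytic HCl in MeOH at room temperature removes the carbonyl-flanked MOM group to give 16, and K2CO3 in MeOH closes it to 17.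

Step 9. Oxygen transfer to the C3-aryl enolate may show poor or reversed facial selectivity, and the enolate may open by β-elimination of the C8a phenoxide. The fallback sets out from 17 and rejoins at 19; it replaces asymmetric induction by resolution. The sodium enolate is hydroxylated with racemic 2-(phenylsulfonyl)-3-phenyloxaziridine to racemic 3-[4-(allyloxy)-2-methoxy-3-(3-methylbut-2-en-1-yl)phenyl]-3-hydroxy-5,7-dimethoxychroman-4-one F4. The enantiomers are separated by preparative chromatography on a cellulose tris(3,5-dimethylphenylcarbamate) phase; the (3S) enantiomer is 19, and (3R)-3-[4-(allyloxy)-2-methoxy-3-(3-methylbut-2-en-1-yl)phenyl]-3-hydroxy-5,7-dimethoxychroman-4-one F5 is set aside.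

Step 10. The Lewis acid may ionise the tertiary benzylic C3–OH (dehydration toward the isoflavone), or cleave the wrong ether, for example the C2' methoxy group held in a chelate with the C3 oxygen. The fallback sets out from 17 and rejoins at 21; it demethylates before C3 is oxidised and carries the C5 oxygen as an allyl ether. Compound 17 with MgI2·OEt2 in THF gives racemic 3-[4-(allyloxy)-2-methoxy-3-(3-methylbut-2-en-1-yl)phenyl]-5-hydroxy-7-methoxychroman-4-one F6. Allyl bromide and K2CO3 in DMF at 60 °C give racemic 5-(allyloxy)-3-[4-(allyloxy)-2-methoxy-3-(3-methylbut-2-en-1-yl)phenyl]-7-methoxychroman-4-one F7. Hydroxylation as in step 9 gives (3S)-5-(allyloxy)-3-[4-(allyloxy)-2-methoxy-3-(3-methylbut-2-en-1-yl)phenyl]-3-hydroxy-7-methoxychroman-4-one F8. Pd(PPh3)4 and morpholine in THF then remove both allyl groups to give 21.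

Further compounds
F1 | step 8 | 1,3-dimethoxy-5-(methoxymethoxy)benzene | COCOc1cc(OC)cc(OC)c1
F2 | step 8 | N-methoxy-N-methyl-2-[4-(allyloxy)-2-methoxy-3-(3-methylbut-2-en-1-yl)phenyl]prop-2-enamide | C=C(C(=O)N(C)OC)c1ccc(OCC=C)c(CC=C(C)C)c1OC
F3 | step 8 | 2-[4-(allyloxy)-2-methoxy-3-(3-methylbut-2-en-1-yl)phenyl]-1-[2,4-dimethoxy-6-(methoxymethoxy)phenyl]prop-2-en-1-one | C=C(C(=O)c1c(OCOC)cc(OC)cc1OC)c1ccc(OCC=C)c(CC=C(C)C)c1OC
F4 | step 9 | racemic 3-[4-(allyloxy)-2-methoxy-3-(3-methylbut-2-en-1-yl)phenyl]-3-hydroxy-5,7-dimethoxychroman-4-one | COc1cc(OC)c2c(c1)OCC(O)(c1ccc(OCC=C)c(CC=C(C)C)c1OC)C2=O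
F5 | step 9 | (3R)-3-[4-(allyloxy)-2-methoxy-3-(3-methylbut-2-en-1-yl)phenyl]-3-hydroxy-5,7-dimethoxychroman-4-one | COc1cc(OC)c2c(c1)OC[C@](O)(c1ccc(OCC=C)c(CC=C(C)C)c1OC)C2=O
F6 | step 10 | racemic 3-[4-(allyloxy)-2-methoxy-3-(3-methylbut-2-en-1-yl)phenyl]-5-hydroxy-7-methoxychroman-4-one | COc1cc(O)c2c(c1)OCC(c1ccc(OCC=C)c(CC=C(C)C)c1OC)C2=O
F7 | step 10 | racemic 5-(allyloxy)-3-[4-(allyloxy)-2-methoxy-3-(3-methylbut-2-en-1-yl)phenyl]-7-methoxychroman-4-one | COc1cc(OCC=C)c2c(c1)OCC(c1ccc(OCC=C)c(CC=C(C)C)c1OC)C2=O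
F8 | step 10 | (3S)-5-(allyloxy)-3-[4-(allyloxy)-2-methoxy-3-(3-methylbut-2-en-1-yl)phenyl]-3-hydroxy-7-methoxychroman-4-one | COc1cc(OCC=C)c2c(c1)OC[C@@](O)(c1ccc(OCC=C)c(CC=C(C)C)c1OC)C2=O
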